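The ochre run has the charges of Sunday's flask, and it reads 91.4% of L at 2.00 min and 99.3% at 4.00 min.

| flask | Z | J | remark | time |
|---|---|---|---|---|
| ochre | 0.020 M | 0.080 M | run made earlier |  |
| violet | 0.010 M | 0.080 M | run made earlier |  |
| blue | 0.040 M | 0.080 M | run made earlier |  |
| amber | 0.020 M | 0.12 M | run made earlier |  |
| Tuesday's | 0.020 M (in portions, 3, over 2.5 min) | 0.0800 M | first portion at the start, last at 2.5 min | 4.0 min |
| Thursday's | 0.020 M (fed, over 2.5 min) | 0.0800 M | all else is in the flask from the start; the feed brings no volume worth counting | 4.0 min |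
| Sunday's | 0.020 M | 0.0800 M | everything together at the start | 4.0 min |
| Wednesday's | 0.020 M | 0.0800 M (fed, over 2.5 min) | all else is in the flask from the start; the feed brings no volume worth counting | 4.0 min |

- ochre (time / min: L / %): 0.250: 20.8; 0.833: 62.8; 1.33: 80.9; 2.00: 91.4; 3.00: 98.4; 4.00: 99.3
- violet (time / min: L / %): 0.167: 11.6; 0.500: 44.2; 0.833: 65.9; 1.33: 82.9; 2.00: 93.4; 2.50: 97.2
- blue (time / min: L / %): 0.167: 11.2; 0.500: 42.3; 0.833: 59.8; 1.33: 76.7; 2.00: 88.3; 2.50: 92.9
- amber (time / min: L / %): 0.200: 20.5; 0.333: 37.1; 0.667: 66.2; 1.33: 90.6; 2.50: 98.6

(readings scatter by 0.5 percentage points)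

- a reading or a percentage of L counts all its forms, free or not

1. the best flask by amount of L, in percent of the Z charged; "all alike" if 1.5 percentage points covers them all (Tuesday's / Thursday's / Sunday's / Wednesday's / all alike)
2. amount of L at the end, in percent of the Z charged, Tuesday's
3. amount of L at the end, in percent of the Z charged, Thursday's
4. amount of L at the end, in percent of the Z charged, Sunday's
5. amount of L at the end, in percent of the Z charged, Wednesday's

I begin with the main step by itself. J stands at four times Z (Z is a quarter of J), so I treat Z as pseudo-first-order. From ochre I read the pace, meaning minus the logarithm of the share of Z left, divided by the time: 1.23 min⁻¹. Pace times the minutes a portion spends in the flask is its exposure, and the share left is exp(−exposure). Sunday's Z has an exposure of 4.92, which leaves 0.740%.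

Now I add late arrival. Tuesday's portions spend 4.0 min, 2.75 min and 1.50 min in the flask, and the mean left is 6.68%. The last portion makes up 5.29% of the Z charged within that mean, and I expect 93.3% of L.

Next comes J. Amber and ochre both have a reading at 1.33 min, so the ratio of their exposures loses the time. It reads 1.43, a little below the J ratio of 1.50, so I make the pace proportional to J's share of its charge. Counting the J fed and not what reacts, Wednesday's feed is worth 1.25 min at full J. That leaves 3.43%, or 96.6% of L.

Last comes the slowing with Z charge. The pace at 2.00 min reads 1.36 min⁻¹ in violet and 1.07 min⁻¹ in blue. Tuesday's, Thursday's, Sunday's and Wednesday's carry ochre's Z charge, so I leave the number unchanged. Of the flasks reckoned so far, my reckoning leaves the least Z in Sunday's.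

The forecast names Sunday's with 99.3%, a figure it describes as “matching the ochre run”, and gives Tuesday's 93%, Thursday's 94.6% and Wednesday's 96.9%.

The flasks give Sunday's as the best at 99.3%, with Wednesday's at 97.2% and Tuesday's at 93.1%.

    Z ⇌ E (K = 1.10, k = 0.0680 s⁻¹)
    J + E → L (k = 0.770 L mol⁻¹ s⁻¹)
    X ⇌ L, rate k3*(cs3 - [L]) while solid is left; crystals form when [L] > cs3 (solubility = 0.450 mM, k = 4.70 s⁻¹)

Of the 6.90% missing from L in Tuesday's at the end, Z holds 3.93% and E, the form Z passes through, holds 3.01%. Thursday's feed is Tuesday's portions spread evenly. The pace gives a feed exposure of 3.07, and the share left at the end of the feed is (1 − exp(−exposure))/exposure, which is 31.1%. The remaining 1.50 min multiplies that by 15.9%. So I reckon 95.1% of L, and Thursday's holds 95.0%.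

The earlier runs and the new flask are calculated for an exercise.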